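At 50 min, when you look into the flask, the epsilon run has been followed to 40.0 min and J reads flat from 15.0 min on, within the scatter. I assume, as the forecast does, that X and Z make J on the catalyst Q, and I follow the rate rather than the concentrations: a start rate times an X factor, a Z factor and a catalyst factor.

| setting | epsilon | eta | flask |
|---|---|---|---|
| X | 0.0020 M | 0.0020 M | 0.0020 M |
| Z | 2.4 mM | 2.4 mM | 2.40 mM |
| G | 1 mM | 1.5 mM | 1.00 mM |
| Q | 50 µM | 50 µM | 50 µM |
| remark | the very flask that is asked about, followed so far | run made earlier |  |
| time |  |  | 50 min |

epsilon run (percent of the X charged): time / min: J / % = 5.00: 69.6; 15.0: 74.0; 25.0: 74.0; 40.0: 74.8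

eta run (percent of the X charged): time / s: J / % = 15.0: 30.3; 40.0: 47.3; 80.0: 56.0; 120: 58.8

(readings scatter by 0.5 percentage points)

- larch: change nothing and wait 50 min more
- birch: at 50 min add Q, 100% of the amount charged, then wait 50 min
- alder: at 50 min take out 90% of the J then present, then wait 50 min
- maple: at 50 min add Z, 50.0% of the amount charged, then wait 50 min

- what is taken out of J is counted as made
- additions bring no volume worth counting

1. J, in percent of the X first charged, at 50 min
2. what to do for the largest gain in J; "none" if nothing gains more than 2 percentage points (larch / birch / alder / maple / none)
3. J present, with what was taken out counted in, in percent of the X first charged, after larch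
4. J present, with what was taken out counted in, in percent of the X first charged, after birch

The eta run starts at about 0.0202 s⁻¹ of the charged X, read over its first interval, and its last interval runs at 7.00 × 10⁻⁴ s⁻¹, slower by a factor of 28.9. At that point J reads about 57.4%, which puts the X factor at 42.6% and, counting one Z per J, the Z factor at 0.522. Their product is larger than the observed rate ratio, so a catalyst factor of 0.156 remains, which I read as catalyst deactivation. Taken as an exponential fall between the middles of those intervals, it gives a life of 49.8 s.

I carry that rate and life over to this flask, although G differs. Its last reading stands 48.2 lives from the start, so I compute no correction and commit to the late mean of 74.3% for now and for larch. Counting one Z per J, I reckon that this flask holds 25.7% of its X and 38.1% of its Z. Their product, 0.0981, is the restart factor: the rate at which a fresh charge of Q starts, over the rate of the first start. Start rate times restart factor times life promises 9.9 percentage points from birch, above the margin, so I reach 84.2%. Taking out J and adding Z bring no fresh Q, so I choose birch.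

The forecast gives 74.5% (73.7% to 75.4%) at 50 min, chooses birch, and gives 74.8% (73.8% to 76%) after larch and 85% (76% to 90%) after birch, slightly above my figure for birch: “So Q is dying, not the reaction balancing.”

    X + Z + Q → Q + J (k = 3.10 × 10⁵ M⁻² s⁻¹)
    G + Z + Q → Q + L (k = 2.50 × 10⁵ M⁻² s⁻¹)
    Q → D (k = 0.00230 s⁻¹)
    2 Q → E (k = 190 M⁻¹ s⁻¹)

The flask gives 74.4% at 50 min, 74.4% after larch and 80.0% after birch, a gain of 5.7 points, so birch is the choice. At 50.0 min, 10.3% of the Z is still free, against my 38.1%. With 25.6% of the X left, the restart factor becomes 0.0264, which reckons to 2.7 points, below the gain the flask shows. The neighbour charged with 2.5 × 10⁻⁴ M of G stands at 83.7% at 16% of its X and 22% of its Z left, so its restart factor is 0.0363, larger than the 0.0264 of this flask.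

(The numbers in the tables come from a simulation for an exercise.)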